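## Structural features

The target is a daucane-type hydroazulene: a cyclopentane (C1–C5) trans-fused through C1/C5 to a cycloheptenone (C1, C5–C10), with a 4-hydroxybenzoate on C6. Atom labels used throughout: C1 is the methyl-bearing quaternary fusion carbon, C2 the secondary carbinol, C3 the ring methylene, C4 the isopropyl carbinol, C5 the fusion methine, C6 the ester carbon, C7=C8 the alkene (methyl on C8), C9 the ketone and C10 the methylene back to C1. All five stereocentres are contiguous (C2–C1–C5–C4 around the small ring, C6 attached to C5), with descriptors C1 R, C2 R, C4 R, C5 S, C6 S. The C1 methyl, C2 hydroxyl and C4 hydroxyl lie on one face; the C5 hydrogen and the C6 ester oxygen lie on the other. Fragile points are the allylic C6 ester, which is γ to the C9 carbonyl and next to the C4 hydroxyl (elimination, acyl migration), the tertiary C4 alcohol (dehydration), the enone (conjugate addition, over-reduction) and the free phenol. The real difficulty is the all-carbon quaternary C1 wedged between C2, C5 and C10 together with the trans fusion, which cannot be repaired by epimerisation because neither fusion atom is enolisable in the target. The feature exploited is that, in the seven-membered ring, the C6 oxygen and the C9 carbonyl are 1,4-related across C7=C8(CH3). An imagined C10–O bond turns C6–C7=C8–C9(=O)–C10 plus that oxygen into the 8-oxabicyclo[3.2.1]oct-3-en-2-one of a 3-oxidopyrylium adduct, leaving C1 and C5 as the alkene partner. The C2/C4 1,3-dioxygenation is an aldol retron, so the small ring can be closed late at C3–C4, away from the fusion atoms.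

## Logic of the disconnections

22 to 21: the phenolic O–H is traced back to an O–acetyl bond. A free phenol would compete in the acylation and is exposed to the oxidant and Lewis acid used earlier. Nothing is gained in skeleton, but the whole aroyl unit can travel protected. The forward step must cleave an aryl acetate without touching the C6 benzoate.

21 to 20: the C2–H bond is cut, so the C2 carbinol becomes a ketone. The ketone is what makes C3 nucleophilic. One stereocentre disappears and a β-hydroxy ketone retron appears. The forward hydride must choose the saturated C2 ketone over the C9 enone and approach anti to the C1 methyl.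

20 to 19: the C3–C4 bond is cut (aldol). It is the only ring bond of the small ring that touches neither fusion atom. The five-membered ring and the C4 stereocentre are removed, leaving a monocyclic cycloheptenone with two carbonyl arms trans on C1 and C5. The forward step needs a nucleophile formed only at C3 that attacks C4 rather than C9 or C7.

19 to 17 and 18: the ester C–O bond at C6 is cut. At this stage the C6 hydroxyl is the only hydroxyl in the molecule, so no selectivity question arises. The aroyl unit is split off as a separate piece. The forward step must acylate a hindered allylic alcohol without β-elimination across C5–C6.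

17 to 16: the C10–H bond is replaced by a C10–O bond to the C6 oxygen. The 1,4-relationship of C6–O and C9=O makes this the retron of an α-alkoxy ketone reduction. The monocycle becomes a bridged bicycle that is a cycloadduct. The forward reduction must break C10–O, not C6–O, and spare the enone and the enol silane.

16 to 15 to 14 to 13: functional-group changes at C2 only (O–Si bond of the enol ether, C2=O, O–Si bond of the silyl ether). C2 must be inert, bulky and stereogenic during the cycloaddition and become the C3 pronucleophile afterwards. The enol silane is made while C10 is still a bridgehead and cannot enolise. This leads to an adduct with a single acceptor carbonyl and a directing centre. The forward steps must avoid base that could open the bridge by elimination from C5.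

13 to 4 and 11 (through 12): the C10–C1 and C6–C5 bonds are cut. This retro-(5+2) removes the seven-membered ring and four stereocentres at once and divides the skeleton into a six-carbon and a nine-carbon piece. The forward step demands E geometry in 11, acyl-endo approach, one alkene face, and enough reactivity from a trisubstituted alkene.

11 to 8 and 9 (through 10), then 8 to 7 to 5 (through 6): the C4–C5 bond is cut (acyl to alkenyl carbon), then the C1–CH3 and C5–I bonds. Syn carbometalation of an alkyne writes the E geometry without an olefination of a ketone. The piece shrinks to a four-carbon alkynol that carries the stereocentre. The forward steps need regio- and syn-selective methylmetalation and retention in both metal exchanges.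

4 to 3 to 2 to 1: the acetal O–acyl bond, then the ring C–O bonds of the pyranone back to a furan, then the alcohol back to an ester. Oxidative ring expansion of a furfuryl alcohol delivers the 1,4-oxygenated pyranone directly. The piece becomes a purchasable furan. The furan methyl must map onto C8.

## Other disconnections considered

Alternative 1: The cut removes C1 from the seven-membered ring (C1–C5 and C1–C10), so that C5–C10 become a benzene ring and C1 a carbenoid carbon. Forward, Rh2(OAc)4, or the bulkier Rh2(O2CCPh3)4 to hold back the 1,2-hydride shift typical of α-alkyl diazoketones, would turn diazoketone A1 into the carbenoid. This cyclopropanates the ipso/ortho bond of the dimethoxytolyl ring, and electrocyclic opening of the norcaradiene gives dihydroazulenone A2 (Buchner reaction). In its favour, both rings, the quaternary methyl and all fifteen skeletal carbons arrive in one catalytic intramolecular step; C6 and C9 already carry oxygen, and the C4 carbinol is the only stereocentre to be bought. Against it here, the carbenoid must choose the free ortho carbon over the methoxy-bearing one, and aromatic substitution or C–H insertion into the isopropyl or silyl ethyl groups may compete on so electron-rich a ring. The C1 configuration rests on 1,3-induction from C4 across a flat ring. After the key step C5 is still trigonal, so the trans C5 hydrogen and the C6 carbinol must come from reducing a tetrasubstituted enol ether, while the C6 and C9 oxygens, now the two ends of an ene-dione equivalent, have to be told apart. In comparison, this route is the better one in ring construction per step and in the likelihood that the bond-forming event occurs at all (no hindered bimolecular partner), and its front end is probably as short. The chosen plan is stronger in stereochemical logic, since the trans fusion and the C6 configuration are written into the cycloaddition itself, and its end-game needs no differentiation of two like carbonyls; overall step counts are expected to be similar.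

Alternative 2: The cut takes the angular methyl back to a cyclopropane methylene bonded to C1 and C10, that is, to the C1=C10 alkene of allylic alcohol A3. Forward, Et2Zn/CH2I2 would form the zinc alkoxide of the C2 hydroxyl, which delivers the methylene to its own face of the alkene and gives cyclopropane A4 (hydroxyl-directed Simmons–Smith reaction). Later the C10–CH2 bond is cleaved, for example through a C9 ketone, to reveal the methyl group and the C10 methylene. In its favour, directed cyclopropanation of cyclic allylic alcohols is among the most dependable stereoselective reactions, it gives exactly the required cis relationship of the C1 methyl and the C2 hydroxyl, and it uses the C2 centre instead of destroying and remaking it. Against it here, the key step adds one carbon and no ring that survives. A3, with the hydroazulene, the C5 hydrogen and the C4, C6, C8 and C9 centres, must therefore come from other chemistry. Four oxygens are kept apart by three silyl ethers of two kinds, and regioselective ring opening, C9 oxidation, C7=C8 dehydrogenation and esterification still follow. In comparison, it is the better plan in predictability of the key step and in direct use of the C2 stereocentre. It is weaker in skeletal bond formation (none against two ring bonds and four stereocentres), in convergence and in protecting-group economy, and its linear sequence is expected to be clearly longer.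

Alternative 3: The cut is C10–C1, with the C6 oxygen reconnected to C9 as an enol ether oxygen; the cycloheptenone becomes the 2-methylenetetrahydrofuran A6 carrying the cyclopentenyl ring on its carbinol carbon. Forward, heating A6 would trigger a [3,3] shift (Claisen ring expansion, boat-like because of the five-membered ring) that forms C10–C1, breaks C6–O and gives cycloheptenone A7 with C5=C6 and the C9 ketone. In its favour, the step is unimolecular and thermally driven, and the C4 carbinol with its isopropyl group comes from the terpene alcohol A5 by ring cleavage and re-closure to a cyclopentene. The quaternary centre is set with chirality transfer from the C6 carbinol carbon. Syn hydroboration of C5=C6 from the face opposite the angular methyl would then place the C5 hydrogen and the C6 hydroxyl as the target has them. Against it here, a sigmatropic shift onto a tetrasubstituted alkene terminus needs forcing conditions under which the exocyclic enol ether can isomerise into the ring. The C6 configuration of A6, which decides the C1 face, must be set on a side-chain carbinol; the C2 oxygen must come from an allylic oxidation; and C7=C8 still has to be introduced. In comparison, it is equal or better as a source of absolute configuration (C4 straight from the chiral pool instead of a relay through a sacrificial centre) and in reliability of the ring-forming event. The chosen plan is more convergent and fixes C1, C5 and C6 together, whereas here C5 and C6 wait for later steps; step counts are expected to be comparable.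

Key step: step 7

Assumption: 1, 5, 9 and 18 are purchased; the (R) configuration of the sacrificial C2 centre is chosen from a transition-state model (C2–O bond anti to the forming C10–C1 bond), and because this centre is erased in step 9 its configuration is a free design variable.

## Steps

Step 1
Reactants: 1 methyl 3-methylfuran-2-carboxylate
Product: 2 (3-methylfuran-2-yl)methanol
Conditions: LiAlH4, Et2O, 0 °C
Reagents that add atoms: none
Why: Hydride reduction of the ester to the primary alcohol; the furan ring is inert to LiAlH4 at 0 °C.

Step 2
Reactants: 2 (3-methylfuran-2-yl)methanol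
Product: 3 6-hydroxy-4-methyl-2H-pyran-3(6H)-one (racemic hemiacetal)
Conditions: NBS, NaHCO3, NaOAc, THF/H2O (4:1), 0 °C
Reagents that add atoms: water, O
Why: Achmatowicz rearrangement: oxidation of the furan at its 2- and 5-positions in water, opening to the ene-dione and re-closure through the primary hydroxyl as the six-membered hemiacetal. The furan 3-methyl ends on C4 of the pyranone, next to the ketone, which is the future C8.

Step 3
Reactants: 3 6-hydroxy-4-methyl-2H-pyran-3(6H)-one
Product: 4 6-acetoxy-4-methyl-2H-pyran-3(6H)-one (racemic)
Conditions: Ac2O, pyridine, DMAP (cat.), CH2Cl2, 0 °C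
Reagents that add atoms: acetic anhydride, CC(=O)OC(C)=O
Why: Acylation of the anomeric hydroxyl makes it the leaving group needed for ylide formation; mild base at 0 °C avoids premature elimination.

Step 4
Reactants: 5 (R)-but-3-yn-2-ol
Product: 7 (R,E)-4-iodo-3-methylbut-3-en-2-ol, via alkenylalane 6 (not isolated)
Conditions: Me3Al (3 equiv), Cp2ZrCl2 (0.25 equiv), CH2Cl2, 0 °C to rt; then I2, THF, −30 °C
Reagents that add atoms: trimethylaluminium, C[Al](C)C; iodine, II
Why: Zirconium-catalysed carboalumination adds methyl and aluminium syn across the terminal alkyne with methyl on the internal carbon (the alcohol is carried as its aluminium alkoxide), and iodinolysis of the C–Al bond goes with retention, so only the E iodide should form. The carbinol centre is not touched.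

Step 5
Reactants: 7 (R,E)-4-iodo-3-methylbut-3-en-2-ol
Product: 8 (R,E)-tert-butyl[(4-iodo-3-methylbut-3-en-2-yl)oxy]dimethylsilane
Conditions: TBSCl, imidazole, DMF, rt
Reagents that add atoms: tert-butyldimethylsilyl chloride, CC(C)(C)[Si](C)(C)Cl
Why: Standard silylation of a secondary alcohol; the silyl ether survives organolithium, amine base and heat and supplies the bulk meant to steer the cycloaddition.

Step 6
Reactants: 8 (R,E)-tert-butyl[(4-iodo-3-methylbut-3-en-2-yl)oxy]dimethylsilane; 9 N-methoxy-N,2-dimethylpropanamide
Product: 11 (R,E)-6-(tert-butyldimethylsilyloxy)-2,5-dimethylhept-4-en-3-one, via alkenyllithium 10 (not isolated)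
Conditions: t-BuLi (2.1 equiv), Et2O, −78 °C; then 9, −78 to 0 °C
Reagents that add atoms: none
Why: Iodine–lithium exchange with retention of alkene geometry, then acylation by the Weinreb amide, whose chelated tetrahedral intermediate prevents over-addition. Lithium is trans to the silyloxy carbon, so silyl migration from oxygen to carbon is not possible.

Step 7
Reactants: 4 6-acetoxy-4-methyl-2H-pyran-3(6H)-one; 11 (R,E)-6-(tert-butyldimethylsilyloxy)-2,5-dimethylhept-4-en-3-one
Product: 13 (1S,5S,6S,7S)-7-[(1R)-1-(tert-butyldimethylsilyloxy)ethyl]-3,7-dimethyl-6-(2-methylpropanoyl)-8-oxabicyclo[3.2.1]oct-3-en-2-one (acyl endo; silyloxyethyl exo), via 4-methyl-3-oxidopyrylium 12 (not isolated)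
Conditions: Et3N (1.5 equiv), MeCN, 60 °C; 4 (3 equiv) added over 12 h to 11 (1 M)
Reagents that add atoms: none
Why: Triethylamine removes the C10 proton of 4 and acetate leaves, giving the planar ylide 12, whose C10 and C6 termini add suprafacially across the C1=C5 bond of 11; the closest known reaction type is the base-induced (5+2) cycloaddition of 3-oxidopyrylium ylides with electron-poor alkenes such as vinyl ketones and acrylates. The seven-membered carbocycle C1–C5–C6–C7–C8–C9–C10 is closed by this cycloaddition, probably with the C10–C1 bond (nucleophilic ylide carbon to the enone β-carbon) ahead of the C6–C5 bond, which also places the acyl-bearing carbon next to C6 as with simple acceptor alkenes. Because the addition is suprafacial on the alkene, the E geometry is carried into C1 and C5: the C1 methyl and the C5 hydrogen end anti, which is the later trans ring fusion. C6 and C10 are tied to each other by the oxygen bridge, and their sense relative to C1 and C5 follows from the endo/exo mode: the acyl group is expected endo (secondary overlap with the ylide π system, and the branched silyloxyethyl arm goes to the less crowded exo side beside the ring oxygen). The absolute sense is set by the C2 silyloxy centre: with the C–O bond anti to the incoming C10 terminus, the C2 methyl turned inside toward the C5 hydrogen and the C2 hydrogen outside beside the C1 methyl, the (R) centre exposes the face that leads to the (1S,5S,6S,7S) adduct. The step needs rate (a β,β-disubstituted enone against self-quenching of 12), helped by slow addition of 4 to warm, concentrated 11 so that 12 stays dilute and its self-adducts can revert; it also needs regio-, endo- and face-selectivity, supplied by the single acceptor group, the size difference of the two C1 substituents and the C2 centre.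

Step 8
Reactants: 13 cycloadduct silyl ether
Product: 14 (1S,5S,6S,7R)-7-[(1R)-1-hydroxyethyl]-3,7-dimethyl-6-(2-methylpropanoyl)-8-oxabicyclo[3.2.1]oct-3-en-2-one
Conditions: HF (48% aq.), MeCN, 0 °C to rt
Reagents that add atoms: none
Why: Acidic fluoride cleavage of the hindered secondary silyl ether, tolerated by the enone, the ketone and the bridging ether (not an acetal). Basic fluoride is avoided because C5–H is α to a ketone and β to the bridge oxygen.

Step 9
Reactants: 14 bicyclic alcohol
Product: 15 (1S,5S,6S,7S)-7-acetyl-3,7-dimethyl-6-(2-methylpropanoyl)-8-oxabicyclo[3.2.1]oct-3-en-2-one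
Conditions: Dess–Martin periodinane, NaHCO3, CH2Cl2, rt
Reagents that add atoms: none
Why: Dess–Martin oxidation of the secondary alcohol to the methyl ketone under buffered, non-basic conditions; this erases the sacrificial C2 centre and creates the C3 pronucleophile.

Step 10
Reactants: 15 bicyclic diketone
Product: 16 (1S,5S,6S,7S)-7-[1-(tert-butyldimethylsilyloxy)ethenyl]-3,7-dimethyl-6-(2-methylpropanoyl)-8-oxabicyclo[3.2.1]oct-3-en-2-one
Conditions: TBSOTf (1.2 equiv), Et3N (2 equiv), CH2Cl2, −78 to 0 °C
Reagents that add atoms: tert-butyldimethylsilyl trifluoromethanesulfonate, CC(C)(C)[Si](C)(C)OS(=O)(=O)C(F)(F)F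
Why: Soft enolisation: O-silylation of the least hindered ketone and deprotonation at its only enolisable position, the C3 methyl. At this bicyclic stage the enone has no enolisable hydrogen (C10 is a bridgehead) and the isobutyryl ketone offers only two hindered methines, so the enol silane is made regiospecifically before C10 becomes a methylene.

Step 11
Reactants: 16 bicyclic enol silane
Product: 17 (4S,5S,6R)-6-[1-(tert-butyldimethylsilyloxy)ethenyl]-4-hydroxy-2,6-dimethyl-5-(2-methylpropanoyl)cyclohept-2-en-1-one
Conditions: SmI2 (2.2 equiv), THF/MeOH (10:1), −78 °C
Reagents that add atoms: none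
Why: Ketyl formation at the enone carbonyl and expulsion of the α-oxygen (samarium diiodide reduction of an α-alkoxy ketone); the bridge C10–O bond stands nearly perpendicular to the enone plane and is well aligned. The resulting 2-oxido-diene can be protonated by methanol only at C10, so the C7=C8–C9=O unit is kept and the C6 hydroxyl is released with its configuration untouched.

Step 12
Reactants: 17 hydroxy enone; 18 4-acetoxybenzoyl chloride
Product: 19 (1S,6R,7S)-6-[1-(tert-butyldimethylsilyloxy)ethenyl]-3,6-dimethyl-7-(2-methylpropanoyl)-4-oxocyclohept-2-en-1-yl 4-acetoxybenzoate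
Conditions: pyridine, DMAP (cat.), CH2Cl2, 0 °C to rt
Reagents that add atoms: none
Why: DMAP-catalysed acylation of the only free hydroxyl installs the complete aroyl ester (phenol masked as acetate) before any other alcohol exists. Pyridine is too weak a base to trigger β-elimination of the new ester across C5–C6 at this temperature.

Step 13
Reactants: 19 enol silane ester
Product: 20 (3R,3aS,4S,8aR)-3-hydroxy-6,8a-dimethyl-1,7-dioxo-3-(propan-2-yl)-1,2,3,3a,4,7,8,8a-octahydroazulen-4-yl 4-acetoxybenzoate
Conditions: TiCl4 (2 equiv), CH2Cl2, −78 °C; aq. NaHCO3
Reagents that add atoms: none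
Why: Intramolecular Mukaiyama aldol addition (5-exo attack of the enol silane carbon C3 on the TiCl4-activated C4 ketone) closes the five-membered ring trans-fused, since the C2 and C4 arms sit trans on the flexible seven-membered ring. The new C4 centre is set by the rotamer about C5–C4 that keeps the isopropyl group beside the C5 hydrogen and turns the carbonyl oxygen toward C6 (reinforced by titanium bridging the C4 carbonyl and the C6 ester oxygen), which places the hydroxyl cis to the C1 methyl.

Step 14
Reactants: 20 β-hydroxy ketone
Product: 21 (1R,3R,3aS,4S,8aR)-1,3-dihydroxy-6,8a-dimethyl-7-oxo-3-(propan-2-yl)-1,2,3,3a,4,7,8,8a-octahydroazulen-4-yl 4-acetoxybenzoate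
Conditions: NaBH4, MeOH/CH2Cl2 (1:1), −78 °C
Reagents that add atoms: none
Why: NaBH4 in MeOH/CH2Cl2 at low temperature reduces saturated ketones in preference to conjugated enones and esters. Hydride should approach the cyclopentanone anti to the adjacent angular C1 methyl (as in trans-hydrindanones), giving the C2 hydroxyl cis to that methyl and to the C4 hydroxyl.

Step 15
Reactants: 21 diol aryl acetate
Product: 22 (1R,3R,3aS,4S,8aR)-1,3-dihydroxy-6,8a-dimethyl-7-oxo-3-(propan-2-yl)-1,2,3,3a,4,7,8,8a-octahydroazulen-4-yl 4-hydroxybenzoate (CNP0199397.1)
Conditions: K2CO3 (0.2 equiv), MeOH, 0 °C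
Reagents that add atoms: none
Why: Methanolysis of the aryl acetate, which is far more labile than the hindered secondary benzoate; the benzoate is deactivated further once the phenoxide forms. No retro-aldol path remains because C2 is now a carbinol.

## Compound list

1 | methyl 3-methylfuran-2-carboxylate | COC(=O)c1occc1C | starting material
2 | (3-methylfuran-2-yl)methanol | Cc1ccoc1CO | intermediate
3 | 6-hydroxy-4-methyl-2H-pyran-3(6H)-one (racemic) | CC1=CC(O)OCC1=O | intermediate
4 | 6-acetoxy-4-methyl-2H-pyran-3(6H)-one (racemic) | CC1=CC(OC(C)=O)OCC1=O | intermediate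
5 | (R)-but-3-yn-2-ol | C[C@@H](O)C#C | starting material
6 | dimethylaluminium (R,E)-4-(dimethylalumanyl)-3-methylbut-3-en-2-olate (alkenylalane, not isolated) | C[C@@H](O[Al](C)C)/C(C)=C/[Al](C)C | intermediate
7 | (R,E)-4-iodo-3-methylbut-3-en-2-ol | C[C@@H](O)/C(C)=C/I | intermediate
8 | (R,E)-tert-butyl[(4-iodo-3-methylbut-3-en-2-yl)oxy]dimethylsilane | C[C@@H](O[Si](C)(C)C(C)(C)C)/C(C)=C/I | intermediate
9 | N-methoxy-N,2-dimethylpropanamide | CC(C)C(=O)N(C)OC | starting material
10 | [(R,E)-3-(tert-butyldimethylsilyloxy)-2-methylbut-1-en-1-yl]lithium (not isolated) | C[C@@H](O[Si](C)(C)C(C)(C)C)/C(C)=C/[Li] | intermediate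
11 | (R,E)-6-(tert-butyldimethylsilyloxy)-2,5-dimethylhept-4-en-3-one | C[C@@H](O[Si](C)(C)C(C)(C)C)/C(C)=C/C(=O)C(C)C | intermediate
12 | 4-methyl-3-oxidopyrylium (not isolated) | Cc1cc[o+]cc1[O-] | intermediate
13 | (1S,5S,6S,7S)-7-[(1R)-1-(tert-butyldimethylsilyloxy)ethyl]-3,7-dimethyl-6-(2-methylpropanoyl)-8-oxabicyclo[3.2.1]oct-3-en-2-one | CC1=C[C@H]2[C@@H](C(=O)C(C)C)[C@@](C)([C@H](O2)C1=O)[C@H](O[Si](C)(C)C(C)(C)C)C | intermediate
14 | (1S,5S,6S,7R)-7-[(1R)-1-hydroxyethyl]-3,7-dimethyl-6-(2-methylpropanoyl)-8-oxabicyclo[3.2.1]oct-3-en-2-one | CC1=C[C@H]2[C@@H](C(=O)C(C)C)[C@@](C)([C@H](O2)C1=O)[C@H](O)C | intermediate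
15 | (1S,5S,6S,7S)-7-acetyl-3,7-dimethyl-6-(2-methylpropanoyl)-8-oxabicyclo[3.2.1]oct-3-en-2-one | CC1=C[C@H]2[C@@H](C(=O)C(C)C)[C@@](C)([C@H](O2)C1=O)C(C)=O | intermediate
16 | (1S,5S,6S,7S)-7-[1-(tert-butyldimethylsilyloxy)ethenyl]-3,7-dimethyl-6-(2-methylpropanoyl)-8-oxabicyclo[3.2.1]oct-3-en-2-one | CC1=C[C@H]2[C@@H](C(=O)C(C)C)[C@@](C)([C@H](O2)C1=O)C(=C)O[Si](C)(C)C(C)(C)C | intermediate
17 | (4S,5S,6R)-6-[1-(tert-butyldimethylsilyloxy)ethenyl]-4-hydroxy-2,6-dimethyl-5-(2-methylpropanoyl)cyclohept-2-en-1-one | CC1=C[C@H](O)[C@@H](C(=O)C(C)C)[C@@](C)(CC1=O)C(=C)O[Si](C)(C)C(C)(C)C | intermediate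
18 | 4-acetoxybenzoyl chloride | CC(=O)Oc1ccc(cc1)C(Cl)=O | starting material
19 | (1S,6R,7S)-6-[1-(tert-butyldimethylsilyloxy)ethenyl]-3,6-dimethyl-7-(2-methylpropanoyl)-4-oxocyclohept-2-en-1-yl 4-acetoxybenzoate | CC1=C[C@H](OC(=O)c2ccc(OC(C)=O)cc2)[C@@H](C(=O)C(C)C)[C@@](C)(CC1=O)C(=C)O[Si](C)(C)C(C)(C)C | intermediate
20 | (3R,3aS,4S,8aR)-3-hydroxy-6,8a-dimethyl-1,7-dioxo-3-(propan-2-yl)-1,2,3,3a,4,7,8,8a-octahydroazulen-4-yl 4-acetoxybenzoate | CC1=C[C@H](OC(=O)c2ccc(OC(C)=O)cc2)[C@@H]2[C@@](C)(CC1=O)C(=O)C[C@@]2(O)C(C)C | intermediate
21 | (1R,3R,3aS,4S,8aR)-1,3-dihydroxy-6,8a-dimethyl-7-oxo-3-(propan-2-yl)-1,2,3,3a,4,7,8,8a-octahydroazulen-4-yl 4-acetoxybenzoate | CC1=C[C@H](OC(=O)c2ccc(OC(C)=O)cc2)[C@@H]2[C@@](C)(CC1=O)[C@H](O)C[C@@]2(O)C(C)C | intermediate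
22 | (1R,3R,3aS,4S,8aR)-1,3-dihydroxy-6,8a-dimethyl-7-oxo-3-(propan-2-yl)-1,2,3,3a,4,7,8,8a-octahydroazulen-4-yl 4-hydroxybenzoate | CC1=C[C@H](OC(=O)c2ccc(O)cc2)[C@@H]2[C@@](C)(CC1=O)[C@H](O)C[C@@]2(O)C(C)C | target

## Step count and least certain steps

Total step count: 15. Longest linear sequence: 12 steps (steps 4–15 from 5; the arm from 1, steps 1–3 and 7–15, is equally long).

Step 7 (key step). The most likely failure is that self-quenching of the ylide outruns addition to the β,β-disubstituted enone, which is a sluggish 2π partner. A second exposure is erosion of face selectivity, because the controlling centre is acyclic and its sense of induction rests on a model. Fallback: replace the acceptor by the less hindered and more electrophilic aldehyde and build the isobutyryl ketone afterwards. Setting out from 8, iodine–lithium exchange (t-BuLi) and formylation with DMF should give (R,E)-4-(tert-butyldimethylsilyloxy)-3-methylpent-2-enal F1. Cycloaddition of F1 with 4 under the conditions of step 7 should give the 6-endo-formyl adduct, 7-[(1R)-1-(tert-butyldimethylsilyloxy)ethyl]-3,7-dimethyl-2-oxo-8-oxabicyclo[3.2.1]oct-3-ene-6-carbaldehyde F2. Addition of i-PrMgCl/CeCl3 at −78 °C, which should prefer the aldehyde over the conjugated ketone, gives the carbinol 7-[(1R)-1-(tert-butyldimethylsilyloxy)ethyl]-6-(1-hydroxy-2-methylpropyl)-3,7-dimethyl-8-oxabicyclo[3.2.1]oct-3-en-2-one F3 (both carbinol epimers serve). Dess–Martin oxidation comes back to the route at 13.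

Step 11. The bridge oxygen is α to the ketone at C10 but also vinylogously related to it at C6 through C7=C8, so scission of the C6–O bond, or conjugate reduction of the enone, may compete with the wanted C10–O scission. Fallback: take the alkene out of play during the reduction. Setting out from 16, conjugate addition of benzenethiol (PhSH, Et3N) at C7 should give the saturated ketone 7-[1-(tert-butyldimethylsilyloxy)ethenyl]-3,7-dimethyl-6-(2-methylpropanoyl)-4-(phenylsulfanyl)-8-oxabicyclo[3.2.1]octan-2-one F4. SmI2/MeOH can then break only the α C10–O bond and gives 6-[1-(tert-butyldimethylsilyloxy)ethenyl]-4-hydroxy-2,6-dimethyl-5-(2-methylpropanoyl)-3-(phenylsulfanyl)cycloheptan-1-one F5. Elimination of thiolate across C7–C8 with DBU restores the enone and comes back to the route at 17.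

Step 13. The enol silane has two other electrophilic sites within reach (the C9 carbonyl, giving a bridged aldol, and C7 by conjugate addition), and the ketone–ketone aldol may revert or dehydrate under the Lewis acid. Fallback: generate the enolate regiospecifically by reduction and let the aldol equilibrate under chelation. Setting out from 19, NBS should convert the enol silane into the bromoketone (1S,6R,7S)-6-(bromoacetyl)-3,6-dimethyl-7-(2-methylpropanoyl)-4-oxocyclohept-2-en-1-yl 4-acetoxybenzoate F6. SmI2 (2 equiv, THF, −78 °C) reduces the α-bromo ketone far faster than the enone, and the resulting enolate of trivalent samarium should close onto the chelated C4 ketone (intramolecular Reformatsky-type aldol), coming back to the route at 20.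

Step 14. The discrimination between the saturated C2 ketone and the conjugated C9 ketone may be incomplete, with hydride also adding at C9; the facial preference at C2 rests on the angular methyl alone. Fallback: reduce both carbonyls on purpose and re-oxidise only the allylic one. Setting out from 20, NaBH4/CeCl3 in MeOH (Luche conditions) should give the triol 1,3,7-trihydroxy-6,8a-dimethyl-3-(propan-2-yl)-1,2,3,3a,4,7,8,8a-octahydroazulen-4-yl 4-acetoxybenzoate F7 (either C9 epimer serves). MnO2 oxidises the allylic C9 carbinol selectively and comes back to the route at 21.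

## Further compounds

F1 | step 7 | (R,E)-4-(tert-butyldimethylsilyloxy)-3-methylpent-2-enal | C[C@@H](O[Si](C)(C)C(C)(C)C)/C(C)=C/C=O
F2 | step 7 | 7-[(1R)-1-(tert-butyldimethylsilyloxy)ethyl]-3,7-dimethyl-2-oxo-8-oxabicyclo[3.2.1]oct-3-ene-6-carbaldehyde (formyl endo) | CC1=C[C@H]2[C@@H](C=O)[C@@](C)([C@H](O2)C1=O)[C@H](O[Si](C)(C)C(C)(C)C)C
F3 | step 7 | 7-[(1R)-1-(tert-butyldimethylsilyloxy)ethyl]-6-(1-hydroxy-2-methylpropyl)-3,7-dimethyl-8-oxabicyclo[3.2.1]oct-3-en-2-one (carbinol epimers) | CC1=C[C@H]2[C@@H](C(O)C(C)C)[C@@](C)([C@H](O2)C1=O)[C@H](O[Si](C)(C)C(C)(C)C)C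
F4 | step 11 | 7-[1-(tert-butyldimethylsilyloxy)ethenyl]-3,7-dimethyl-6-(2-methylpropanoyl)-4-(phenylsulfanyl)-8-oxabicyclo[3.2.1]octan-2-one | CC1C(Sc3ccccc3)[C@H]2[C@@H](C(=O)C(C)C)[C@@](C)([C@H](O2)C1=O)C(=C)O[Si](C)(C)C(C)(C)C
F5 | step 11 | 6-[1-(tert-butyldimethylsilyloxy)ethenyl]-4-hydroxy-2,6-dimethyl-5-(2-methylpropanoyl)-3-(phenylsulfanyl)cycloheptan-1-one | CC1C(Sc2ccccc2)[C@H](O)[C@@H](C(=O)C(C)C)[C@@](C)(CC1=O)C(=C)O[Si](C)(C)C(C)(C)C
F6 | step 13 | (1S,6R,7S)-6-(bromoacetyl)-3,6-dimethyl-7-(2-methylpropanoyl)-4-oxocyclohept-2-en-1-yl 4-acetoxybenzoate | CC1=C[C@H](OC(=O)c2ccc(OC(C)=O)cc2)[C@@H](C(=O)C(C)C)[C@@](C)(CC1=O)C(=O)CBr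
F7 | step 14 | 1,3,7-trihydroxy-6,8a-dimethyl-3-(propan-2-yl)-1,2,3,3a,4,7,8,8a-octahydroazulen-4-yl 4-acetoxybenzoate (C7 carbinol epimers) | CC1=C[C@H](OC(=O)c2ccc(OC(C)=O)cc2)[C@@H]2[C@@](C)(CC1O)[C@H](O)C[C@@]2(O)C(C)C
A1 | alternative 1 | (5R)-2-diazo-5-(2,5-dimethoxy-4-methylphenyl)-6-methyl-5-(triethylsilyloxy)heptan-3-one | CC(=[N+]=[N-])C(=O)C[C@@](O[Si](CC)(CC)CC)(C(C)C)c1cc(OC)c(C)cc1OC
A2 | alternative 1 | (3R,8aR)-4,7-dimethoxy-6,8a-dimethyl-3-(propan-2-yl)-3-(triethylsilyloxy)-3,8a-dihydroazulen-1(2H)-one | CC1=CC(OC)=C2[C@@](C)(C=C1OC)C(=O)C[C@@]2(O[Si](CC)(CC)CC)C(C)C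
A3 | alternative 2 | hydroazulene allylic alcohol with C1=C10, free C2 hydroxyl, C4 and C9 triethylsilyl ethers and C6 tert-butyldimethylsilyl ether | C[C@@H]1C[C@H](O[Si](C)(C)C(C)(C)C)[C@@H]2C(=C[C@H]1O[Si](CC)(CC)CC)[C@H](O)C[C@@]2(O[Si](CC)(CC)CC)C(C)C
A4 | alternative 2 | C1,C10-cyclopropane with the methylene cis to the C2 hydroxyl | C[C@@H]1C[C@H](O[Si](C)(C)C(C)(C)C)[C@@H]2[C@@]3([C@@H](C3)[C@H]1O[Si](CC)(CC)CC)[C@H](O)C[C@@]2(O[Si](CC)(CC)CC)C(C)C
A5 | alternative 3 | (S)-terpinen-4-ol, (S)-4-methyl-1-(propan-2-yl)cyclohex-3-en-1-ol | CC1=CC[C@@](O)(CC1)C(C)C
A6 | alternative 3 | 3-methyl-2-methylenetetrahydrofuran bearing at C5 the 2-methyl-3-(tert-butyldimethylsilyloxy)-5-(propan-2-yl)-5-(triethylsilyloxy)cyclopent-1-enyl group | C=C1O[C@@H](C[C@H]1C)C1=C(C)[C@H](O[Si](C)(C)C(C)(C)C)C[C@@]1(O[Si](CC)(CC)CC)C(C)C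
A7 | alternative 3 | bicyclic cyclohept-4-enone with C5=C6, C9 ketone, quaternary C1, C2 tert-butyldimethylsilyl ether and C4 triethylsilyl ether | C[C@@H]1CC=C2[C@@](C)(CC1=O)[C@H](O[Si](C)(C)C(C)(C)C)C[C@@]2(O[Si](CC)(CC)CC)C(C)C
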